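## Retrosynthetic overview

- The hydroquinone oxygen is installed last: the o-cresol-derived phenol is dearomatised to the p-quinone and reduced back to the aromatic diol.
- Key disconnection, ArCH2–CH= bond: an (E)-alkenylalane adds to an o-quinone methide made in the same flask by dearomatising a simple salicyl alcohol carbonate. The alane comes from Zr-catalysed methylalumination of a homopropargylic alcohol.
- The single stereocentre comes from a catalytic asymmetric propargylation of a furyl-substituted geranial.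
- Furan–terpene bond: γ-alkylation of a 2-silyloxyfuran with 8-bromogeranyl acetate.
- Rings: none is built from acyclic atoms. The benzene ring is bought as o-cresol. The furan ring is bought as 3-methylfuran-2(5H)-one and aromatised in step 5.

Assumption: (R)-TRIP sends the allenylboronate to the same aldehyde face as in its allylborations (Re face, giving the R carbinol here); if Mosher analysis of the propargylation product shows the opposite, (S)-TRIP is used.

## Route

**Step 1**
Reactants: 1 geranyl acetate [(2E)-3,7-dimethylocta-2,6-dien-1-yl acetate]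
Product: 2 (2E,6E)-8-hydroxy-3,7-dimethylocta-2,6-dien-1-yl acetate
Conditions: SeO2 (0.3 equiv), t-BuOOH (3 equiv), salicylic acid (0.1 equiv), CH2Cl2, rt, 36 h
Reagents that add atoms: selenium dioxide, O=[Se]=O (catalytic oxygen carrier); tert-butyl hydroperoxide, CC(C)(C)OO (terminal oxidant)
Why: Riley-type allylic oxidation (ene reaction, then [2,3]-sigmatropic shift) hydroxylates the (E)-methyl of the electron-richer terminal alkene, which fixes the 6E geometry.

**Step 2**
Reactants: 2 (2E,6E)-8-hydroxy-3,7-dimethylocta-2,6-dien-1-yl acetate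
Product: 3 (2E,6E)-8-bromo-3,7-dimethylocta-2,6-dien-1-yl acetate
Conditions: CBr4 (1.3 equiv), PPh3 (1.3 equiv), CH2Cl2, −20 → 0 °C, 1 h
Reagents that add atoms: carbon tetrabromide, BrC(Br)(Br)Br
Why: Appel bromination of the primary allylic alcohol under neutral conditions proceeds by SN2 at the CH2 without allylic transposition or loss of alkene geometry.

**Step 3**
Reactants: 4 3-methylfuran-2(5H)-one
Product: 5 trimethyl[(3-methylfuran-2-yl)oxy]silane
Conditions: TMSOTf (1.1 equiv), Et3N (1.3 equiv), CH2Cl2, 0 °C, 1 h; pentane extraction, distillation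
Reagents that add atoms: trimethylsilyl trifluoromethanesulfonate, C[Si](C)(C)OS(=O)(=O)C(F)(F)F
Why: Soft enolisation and O-silylation of the butenolide (silyl dienol ether formation) gives the aromatic 2-silyloxyfuran, whose only free α-position is C-5.

**Step 4**
Reactants: 3 (2E,6E)-8-bromo-3,7-dimethylocta-2,6-dien-1-yl acetate; 5 trimethyl[(3-methylfuran-2-yl)oxy]silane (1.3 equiv)
Product: 6 (2E,6E)-3,7-dimethyl-8-(4-methyl-5-oxo-2,5-dihydrofuran-2-yl)octa-2,6-dien-1-yl acetate
Conditions: AgO2CCF3 (1.1 equiv), CH2Cl2, −78 → −40 °C, dark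
Reagents that add atoms: none
Why: Silver-assisted ionisation of the allylic bromide gives an allyl cation that C-5 of the silyloxyfuran captures at its unhindered primary terminus (vinylogous Mukaiyama-type γ-alkylation, breaking the furan aromaticity to the butenolide); the new lactone stereocentre is racemic and is erased in step 5.

**Step 5**
Reactants: 6 (2E,6E)-3,7-dimethyl-8-(4-methyl-5-oxo-2,5-dihydrofuran-2-yl)octa-2,6-dien-1-yl acetate
Product: 8 (2E,6E)-3,7-dimethyl-8-(4-methylfuran-2-yl)octa-2,6-dien-1-ol, via lactol 7 (not isolated)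
Conditions: i-Bu2AlH (4.5 equiv), CH2Cl2, −78 °C, 1 h; then cold 1 M aq. HCl, 0 °C, 20 min
Reagents that add atoms: none
Why: 1,2-Reduction of the butenolide carbonyl gives the lactol, which loses water on acidic work-up to aromatise as the regiodefined 2,4-disubstituted furan (reductive aromatisation), while the same hydride cleaves the acetate.

**Step 6**
Reactants: 8 (2E,6E)-3,7-dimethyl-8-(4-methylfuran-2-yl)octa-2,6-dien-1-ol
Product: 9 (2E,6E)-3,7-dimethyl-8-(4-methylfuran-2-yl)octa-2,6-dienal
Conditions: MnO2 (15 equiv), CH2Cl2, rt, 3 h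
Reagents that add atoms: none
Why: Chemoselective MnO2 oxidation of the primary allylic alcohol gives the (2E)-enal without touching the furan or isomerising the alkene.

**Step 7**
Reactants: 9 (2E,6E)-3,7-dimethyl-8-(4-methylfuran-2-yl)octa-2,6-dienal; 10 allenylboronic acid pinacol ester [4,4,5,5-tetramethyl-2-(propa-1,2-dien-1-yl)-1,3,2-dioxaborolane] (1.5 equiv)
Product: 11 (4R,5E,9E)-6,10-dimethyl-11-(4-methylfuran-2-yl)undeca-5,9-dien-1-yn-4-ol
Conditions: (R)-TRIP [(R)-3,3′-bis(2,4,6-triisopropylphenyl)-1,1′-binaphthyl-2,2′-diyl hydrogen phosphate] (10 mol %), 4 Å MS, toluene, −20 °C, 72 h; aqueous work-up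
Reagents that add atoms: none
Why: Chiral phosphoric acid-catalysed asymmetric propargylation through a closed six-membered SE2′ transition state, in which the (R)-catalyst exposes the Re face of the enal and so sets the 4R carbinol; 1,2-addition is exclusive and only the homopropargylic regioisomer forms.

**Step 8**
Reactants: 12 o-cresol (2-methylphenol)
Product: 13 2-hydroxy-3-methylbenzaldehyde
Conditions: MgCl2 (1.5 equiv), Et3N (3.75 equiv), (CH2O)n (6.75 equiv), THF, reflux, 4 h; 1 M aq. HCl
Reagents that add atoms: paraformaldehyde (as formaldehyde), C=O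
Why: Magnesium phenoxide-directed ortho-formylation delivers formaldehyde only to the free ortho position, and a second formaldehyde oxidises the benzylic alkoxide by hydride transfer.

**Step 9**
Reactants: 13 2-hydroxy-3-methylbenzaldehyde
Product: 14 tert-butyl (2-formyl-6-methylphenyl) carbonate
Conditions: Boc2O (1.2 equiv), DMAP (5 mol %), i-Pr2NEt (1.2 equiv), THF, 0 °C → rt
Reagents that add atoms: di-tert-butyl dicarbonate, CC(C)(C)OC(=O)OC(=O)OC(C)(C)C
Why: DMAP-catalysed O-acylation of the phenol installs the carbonate that later acts as the migrating trigger and leaving group.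

**Step 10**
Reactants: 14 tert-butyl (2-formyl-6-methylphenyl) carbonate
Product: 15 tert-butyl [2-(hydroxymethyl)-6-methylphenyl] carbonate
Conditions: BH3·THF (1.0 equiv), THF, −10 → 0 °C, 30 min; MeOH quench
Reagents that add atoms: none
Why: Neutral borane reduction of the aldehyde never generates a free alkoxide, so the carbonate neither migrates nor eliminates prematurely.

**Step 11 (key step)**
Reactants: 11 (4R,5E,9E)-6,10-dimethyl-11-(4-methylfuran-2-yl)undeca-5,9-dien-1-yn-4-ol; 15 tert-butyl [2-(hydroxymethyl)-6-methylphenyl] carbonate (1.5 equiv)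
Product: 19 2-[(2E,5R,6E,10E)-5-hydroxy-3,7,11-trimethyl-12-(4-methylfuran-2-yl)dodeca-2,6,10-trien-1-yl]-6-methylphenol, via alkenylalane 16 (not isolated), via phenoxide carbonate 17 (not isolated), via o-quinone methide 18 (not isolated)
Conditions: (a) 11, Me3Al (3 equiv), Cp2ZrCl2 (0.25 equiv), CH2Cl2, 0 °C → rt, 12 h; excess Me3Al and solvent removed in vacuo, residue in Et2O; (b) CuBr·SMe2 (0.1 equiv), −78 °C; then 15 pre-treated with t-BuMgCl (1.5 equiv, Et2O, −78 °C) added by cannula, −78 → 0 °C, 3 h; (c) aq. KNaC4H4O6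
Reagents that add atoms: trimethylaluminium, C[Al](C)C
Why: Proposed new method: syn-methylalumination of the terminal alkyne (Negishi carboalumination, free hydroxyl carried as its aluminium alkoxide) gives the (E)-alkenylalane 16; the chloromagnesium alkoxide of 15 transfers its Boc group to the benzylic oxygen (17) and expels tert-butyl carbonate, dearomatising the ring to o-quinone methide 18; this locked s-cis enone takes up the alkenyl group at its exocyclic methylene, either through a six-membered Al–O-bound transition state or through an alkenylcopper formed by monovalent copper catalysis, and re-aromatisation drives the C–C bond formation with retention of the E geometry and no effect on the carbinol; the closest known reactions are Grignard capture of o-quinone methides generated by the same Boc-migration cascade, uncatalysed conjugate addition of alkenylalanes to s-cis enones, and copper-catalysed conjugate addition of carboalumination-derived alkenylalanes to enones.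

**Step 12**
Reactants: 19 2-[(2E,5R,6E,10E)-5-hydroxy-3,7,11-trimethyl-12-(4-methylfuran-2-yl)dodeca-2,6,10-trien-1-yl]-6-methylphenol
Product: 21 2-[(2E,5R,6E,10E)-5-hydroxy-3,7,11-trimethyl-12-(4-methylfuran-2-yl)dodeca-2,6,10-trien-1-yl]-6-methylbenzene-1,4-diol (CNP0172089.2), via quinone 20 (not isolated)
Conditions: (KSO3)2NO (2.5 equiv), KH2PO4 buffer (pH 6), acetone–H2O, 0 °C → rt, 2 h; then Na2S2O4 (5 equiv), H2O, Ar, 15 min
Reagents that add atoms: potassium nitrosodisulfonate, [K+].[K+].[O-]S(=O)(=O)N([O])S(=O)(=O)[O-]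
Why: Teuber oxidation, in which one equivalent of the nitroxyl abstracts the phenolic hydrogen and a second oxygenates the free para position, dearomatises the 2,6-disubstituted phenol to the p-quinone, which dithionite reduces to the hydroquinone; furan, alkenes and the allylic alcohol are inert to both reagents.

## Compound list

1 | geranyl acetate, (2E)-3,7-dimethylocta-2,6-dien-1-yl acetate | C/C(=C\COC(C)=O)CCC=C(C)C | starting material
2 | (2E,6E)-8-hydroxy-3,7-dimethylocta-2,6-dien-1-yl acetate | C/C(=C\COC(C)=O)CC/C=C(\C)CO | intermediate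
3 | (2E,6E)-8-bromo-3,7-dimethylocta-2,6-dien-1-yl acetate | C/C(=C\COC(C)=O)CC/C=C(\C)CBr | intermediate
4 | 3-methylfuran-2(5H)-one | CC1=CCOC1=O | starting material
5 | trimethyl[(3-methylfuran-2-yl)oxy]silane | Cc1ccoc1O[Si](C)(C)C | intermediate
6 | (2E,6E)-3,7-dimethyl-8-(4-methyl-5-oxo-2,5-dihydrofuran-2-yl)octa-2,6-dien-1-yl acetate (racemic at the lactone carbon) | C/C(=C\COC(C)=O)CC/C=C(\C)CC1C=C(C)C(=O)O1 | intermediate
7 | 5-[(2E,6E)-8-hydroxy-2,6-dimethylocta-2,6-dien-1-yl]-3-methyl-2,5-dihydrofuran-2-ol (lactol, not isolated) | C/C(=C\CO)CC/C=C(\C)CC1C=C(C)C(O)O1 | intermediate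
8 | (2E,6E)-3,7-dimethyl-8-(4-methylfuran-2-yl)octa-2,6-dien-1-ol | C/C(=C\CO)CC/C=C(\C)Cc1cc(C)co1 | intermediate
9 | (2E,6E)-3,7-dimethyl-8-(4-methylfuran-2-yl)octa-2,6-dienal | C/C(=C\C=O)CC/C=C(\C)Cc1cc(C)co1 | intermediate
10 | allenylboronic acid pinacol ester, 4,4,5,5-tetramethyl-2-(propa-1,2-dien-1-yl)-1,3,2-dioxaborolane | C=C=CB1OC(C)(C)C(C)(C)O1 | starting material
11 | (4R,5E,9E)-6,10-dimethyl-11-(4-methylfuran-2-yl)undeca-5,9-dien-1-yn-4-ol | C/C(=C\[C@H](O)CC#C)CC/C=C(\C)Cc1cc(C)co1 | intermediate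
12 | o-cresol (2-methylphenol) | Cc1ccccc1O | starting material
13 | 2-hydroxy-3-methylbenzaldehyde | Cc1cccc(C=O)c1O | intermediate
14 | tert-butyl (2-formyl-6-methylphenyl) carbonate | Cc1cccc(C=O)c1OC(=O)OC(C)(C)C | intermediate
15 | tert-butyl [2-(hydroxymethyl)-6-methylphenyl] carbonate | Cc1cccc(CO)c1OC(=O)OC(C)(C)C | intermediate
16 | [(1E,4R,5E,9E)-4-[(dimethylalumanyl)oxy]-2,6,10-trimethyl-11-(4-methylfuran-2-yl)undeca-1,5,9-trien-1-yl]dimethylalumane (not isolated) | C/C(=C\[C@H](O[Al](C)C)C/C(C)=C/[Al](C)C)CC/C=C(\C)Cc1cc(C)co1 | intermediate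
17 | tert-butyl (2-hydroxy-3-methylbenzyl) carbonate, present as its chloromagnesium phenoxide (not isolated) | Cc1cccc(COC(=O)OC(C)(C)C)c1O | intermediate
18 | 2-methyl-6-methylidenecyclohexa-2,4-dien-1-one (o-quinone methide, not isolated) | C=C1C=CC=C(C)C1=O | intermediate
19 | 2-[(2E,5R,6E,10E)-5-hydroxy-3,7,11-trimethyl-12-(4-methylfuran-2-yl)dodeca-2,6,10-trien-1-yl]-6-methylphenol | C/C(=C\[C@H](O)C/C(C)=C/Cc1cccc(C)c1O)CC/C=C(\C)Cc1cc(C)co1 | intermediate
20 | 2-[(2E,5R,6E,10E)-5-hydroxy-3,7,11-trimethyl-12-(4-methylfuran-2-yl)dodeca-2,6,10-trien-1-yl]-6-methylcyclohexa-2,5-diene-1,4-dione (not isolated) | C/C(=C\[C@H](O)C/C(C)=C/CC1=CC(=O)C=C(C)C1=O)CC/C=C(\C)Cc1cc(C)co1 | intermediate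
21 | 2-[(2E,5R,6E,10E)-5-hydroxy-3,7,11-trimethyl-12-(4-methylfuran-2-yl)dodeca-2,6,10-trien-1-yl]-6-methylbenzene-1,4-diol | C/C(=C\[C@H](O)C/C(C)=C/Cc1cc(O)cc(C)c1O)CC/C=C(\C)Cc1cc(C)co1 | target

## Step count and risks

Total steps: 12. Longest linear sequence: 8 (steps 1, 2, 4, 5, 6, 7, 11, 12).

**Step 11 (most likely to fail).** The alane capture of the o-quinone methide is unprecedented; the aluminium species may slow the Boc migration, and residual methyl groups may compete for the quinone methide. The fallback avoids the quinone methide and sets out from 15 and from alane 16 (made from 11 as in part (a) of step 11), coming back at 19. Alcohol 15 is brominated (CBr4, PPh3, CH2Cl2, 0 °C) to tert-butyl [2-(bromomethyl)-6-methylphenyl] carbonate F1. Alane 16 is cross-coupled with F1 under Pd(PPh3)4 catalysis (zerovalent palladium, 5 mol %, THF, rt; Negishi alkenylalane–benzyl halide coupling) to give tert-butyl {2-[(2E,5R,6E,10E)-5-hydroxy-3,7,11-trimethyl-12-(4-methylfuran-2-yl)dodeca-2,6,10-trien-1-yl]-6-methylphenyl} carbonate F2. Methanolysis (K2CO3, MeOH, rt) then releases phenol 19.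

**Step 4.** The silver-generated allyl cation may be captured at its secondary terminus or by trifluoroacetate. The fallback replaces the cationic alkylation by a cross-coupling; it sets out from 4 and 3 and comes back at 6. Butenolide 4 is silylated (TIPSOTf, Et3N, CH2Cl2) to 3-methyl-2-[(triisopropylsilyl)oxy]furan F3. Lithiation at the only free α-position (s-BuLi, TMEDA, THF, −78 → 0 °C) and transmetalation with ZnCl2 gives chloro{4-methyl-5-[(triisopropylsilyl)oxy]furan-2-yl}zinc F4, which tolerates the acetate. Pd(PPh3)4-catalysed coupling with bromide 3 (THF, 0 °C → rt) gives (2E,6E)-3,7-dimethyl-8-{4-methyl-5-[(triisopropylsilyl)oxy]furan-2-yl}octa-2,6-dien-1-yl acetate F5. Desilylation with Bu4NF/AcOH (THF, 0 °C), then brief Et3N equilibration to the conjugated isomer, gives butenolide 6.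

**Step 12.** The late oxidation may be sluggish on the lipophilic substrate, or the quinone may be lost to side reactions before reduction. The fallback carries the para oxygen from the start and needs no oxidation; it sets out from alkyne 11 (as alane 16) and comes back at 21.
- Purchased 2-methylbenzene-1,4-diol F6 is monosilylated at the less hindered hydroxyl (TIPSCl, imidazole, DMF, 0 °C) to 2-methyl-4-[(triisopropylsilyl)oxy]phenol F7.
- ortho-Formylation (MgCl2, Et3N, (CH2O)n, THF, reflux) gives 2-hydroxy-3-methyl-5-[(triisopropylsilyl)oxy]benzaldehyde F8.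
- Boc2O/DMAP gives tert-butyl {2-formyl-6-methyl-4-[(triisopropylsilyl)oxy]phenyl} carbonate F9.
- BH3·THF gives tert-butyl {2-(hydroxymethyl)-6-methyl-4-[(triisopropylsilyl)oxy]phenyl} carbonate F10.
- F10 is coupled with alane 16 exactly as in step 11 to give 2-[(2E,5R,6E,10E)-5-hydroxy-3,7,11-trimethyl-12-(4-methylfuran-2-yl)dodeca-2,6,10-trien-1-yl]-6-methyl-4-[(triisopropylsilyl)oxy]phenol F11.
- Bu4NF/AcOH (THF, 0 °C, Ar) removes the silyl group and gives 21.

## Further compounds

F1 | step 11 | tert-butyl [2-(bromomethyl)-6-methylphenyl] carbonate | Cc1cccc(CBr)c1OC(=O)OC(C)(C)C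
F2 | step 11 | tert-butyl {2-[(2E,5R,6E,10E)-5-hydroxy-3,7,11-trimethyl-12-(4-methylfuran-2-yl)dodeca-2,6,10-trien-1-yl]-6-methylphenyl} carbonate | C/C(=C\[C@H](O)C/C(C)=C/Cc1cccc(C)c1OC(=O)OC(C)(C)C)CC/C=C(\C)Cc1cc(C)co1
F3 | step 4 | 3-methyl-2-[(triisopropylsilyl)oxy]furan | Cc1ccoc1O[Si](C(C)C)(C(C)C)C(C)C
F4 | step 4 | chloro{4-methyl-5-[(triisopropylsilyl)oxy]furan-2-yl}zinc | Cc1cc([Zn]Cl)oc1O[Si](C(C)C)(C(C)C)C(C)C
F5 | step 4 | (2E,6E)-3,7-dimethyl-8-{4-methyl-5-[(triisopropylsilyl)oxy]furan-2-yl}octa-2,6-dien-1-yl acetate | C/C(=C\COC(C)=O)CC/C=C(\C)Cc1cc(C)c(O[Si](C(C)C)(C(C)C)C(C)C)o1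
F6 | step 12 | 2-methylbenzene-1,4-diol (purchased) | Cc1cc(O)ccc1O
F7 | step 12 | 2-methyl-4-[(triisopropylsilyl)oxy]phenol | Cc1cc(O[Si](C(C)C)(C(C)C)C(C)C)ccc1O
F8 | step 12 | 2-hydroxy-3-methyl-5-[(triisopropylsilyl)oxy]benzaldehyde | Cc1cc(O[Si](C(C)C)(C(C)C)C(C)C)cc(C=O)c1O
F9 | step 12 | tert-butyl {2-formyl-6-methyl-4-[(triisopropylsilyl)oxy]phenyl} carbonate | Cc1cc(O[Si](C(C)C)(C(C)C)C(C)C)cc(C=O)c1OC(=O)OC(C)(C)C
F10 | step 12 | tert-butyl {2-(hydroxymethyl)-6-methyl-4-[(triisopropylsilyl)oxy]phenyl} carbonate | Cc1cc(O[Si](C(C)C)(C(C)C)C(C)C)cc(CO)c1OC(=O)OC(C)(C)C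
F11 | step 12 | 2-[(2E,5R,6E,10E)-5-hydroxy-3,7,11-trimethyl-12-(4-methylfuran-2-yl)dodeca-2,6,10-trien-1-yl]-6-methyl-4-[(triisopropylsilyl)oxy]phenol | C/C(=C\[C@H](O)C/C(C)=C/Cc1cc(O[Si](C(C)C)(C(C)C)C(C)C)cc(C)c1O)CC/C=C(\C)Cc1cc(C)co1
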